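**Target:** CNP0138236.2, 1α-acetoxy-8α-angeloyloxy-10αH-eremophil-11-en-9-one, (1S,4S,5R,7R,8R,10S); trans-decalin with 4β,5β-dimethyl, 7β-isopropenyl, 8α-O-angelate (Z), 9-ketone and 1α-OAc.

**Retrosynthetic overview**
1. Target ⇐ C1 acetylation and C8 angeloylation of the 1α,8α-dihydroxy-9-ketone; the 8α-OH comes from Rubottom oxidation of a Δ8 enol silane.
2. Isopropenyl group plus Δ8 enol silane ⇐ new titanium/cobalt radical-relay opening of a gem-dimethylcyclopropyl ketone; the carane cyclopropane is a masked isopropenyl group and a β-face shield.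
3. 1α-OH and 10α-H (trans fusion) ⇐ α-face hydroboration of a Δ1(10) alkene; 4β-methyl ⇐ α-face hydrogenation of a 4(15)-methylene.
4. Ring A ⇐ conjugate addition of a 2-alkenyl Grignard (C15, C4–C1) to (−)-car-3-en-5-one anti to the cyclopropane (quaternary C5), then intramolecular aldol condensation (C1–C10).
5. Ring B and C7 ⇐ (+)-3-carene (chiral pool). Ring order: ring B is present from the start, ring A is built second, the cyclopropane is opened last.

Assumption: eremophilane numbering is used for the decalin compounds (C14 on C5 drawn β; "8,11-cyclo" means an extra C8–C11 bond, i.e. the carane cyclopropane on C7/C8), and commercial (+)-3-carene is the (1S,6R) enantiomer.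

**Route**

Step 1
Reactants: 1 (+)-3-carene
Product: 2 (−)-car-3-en-5-one [(1R,6S)-4,7,7-trimethylbicyclo[4.1.0]hept-3-en-2-one]
Conditions: t-BuOOH (70% aq.), CrO3 (5 mol %), CH2Cl2, rt
Reagents that add atoms: tert-butyl hydroperoxide, CC(C)(C)OO
Why: Chromium-catalysed allylic C–H oxidation converts the ring CH2 next to the unsubstituted olefinic carbon into the enone carbonyl; no stereocentre is formed and the two cyclopropane stereocentres are untouched.

Step 2
Reactants: 3 2,3-dibromopropene; 4 (1,3-dioxolan-2-ylmethyl)magnesium bromide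
Product: 5 2-(3-bromobut-3-en-1-yl)-1,3-dioxolane
Conditions: CuI (5 mol %), THF, −20 °C → rt
Reagents that add atoms: none
Why: Copper-catalysed allylic substitution (Grignard cross-coupling) at the allylic C–Br; the vinylic bromide is inert and no stereocentre is formed.

Step 3
Reactants: 2 (−)-car-3-en-5-one; 5 2-(3-bromobut-3-en-1-yl)-1,3-dioxolane
Product: 8 (1R,4S,6S)-4-[4-(1,3-dioxolan-2-yl)but-1-en-2-yl]-4,7,7-trimethylbicyclo[4.1.0]heptan-2-one, via alkenylmagnesium bromide 6 (not isolated), via trimethylsilyl enol ether 7 (not isolated)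
Conditions: Mg, THF, 50 °C; then 2, CuBr·SMe2 (15 mol %), Me3SiCl, HMPA, THF, −78 → −30 °C; then 10% aq. citric acid, 0 °C
Reagents that add atoms: none
Why: Copper-catalysed, Me3SiCl-accelerated conjugate addition of the alkenyl Grignard reagent; the endo methyl of the gem-dimethylcyclopropane blocks the syn face, so the nucleophile enters anti to the cyclopropane and the quaternary C5 is set with its methyl cis to the cyclopropane.

Step 4
Reactants: 8 keto acetal
Product: 10 7αH,8αH-8,11-cycloeremophila-1(10),4(15)-dien-9-one, via keto aldehyde 9 (not isolated)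
Conditions: AcOH/H2O/THF (3:1:1), 45 °C; then KOH (0.2 equiv), MeOH, rt, 0.02 M
Reagents that add atoms: none
Why: Acetal hydrolysis followed by intramolecular aldol condensation (Robinson-type ring closure); C10 is the only enolisable ketone α-carbon (C8 is a cyclopropane CH), six-membered closure onto the aldehyde and dehydration give the conjugated enone, while the competing aldehyde-enolate aldol is reversible and cannot dehydrate at a bridgehead.

Step 5
Reactants: 10 dienone
Product: 11 7αH,8αH-8,11-cycloeremophil-1(10)-en-9-one (4β-methyl)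
Conditions: H2 (1 atm), RhCl(PPh3)3 (5 mol %), benzene, rt
Reagents that add atoms: none
Why: Homogeneous hydrogenation with RhCl(PPh3)3 is selective for the 1,1-disubstituted exocyclic alkene over the trisubstituted enone; H2 is delivered to the α face, anti to the pseudoaxial C5 methyl on the neighbouring carbon, which sets C4 as 4β-methyl (4S).

Step 6
Reactants: 11 enone
Product: 12 7αH,8αH-8,11-cycloeremophil-1(10)-en-9β-ol
Conditions: NaBH4, CeCl3·7H2O, MeOH, −40 °C
Reagents that add atoms: none
Why: Luche 1,2-reduction; hydride attacks anti to the cyclopropane to give the 9β-alcohol, a temporary centre that is removed again in step 9.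

Step 7
Reactants: 12 allylic alcohol
Product: 13 7αH,8αH,10αH-8,11-cycloeremophilane-1α,9β-diol
Conditions: BH3·THF (3 equiv), THF, 0 °C → rt; then 3 M NaOH, 30% H2O2, 0 °C
Reagents that add atoms: hydrogen peroxide, OO
Why: Hydroboration–oxidation; syn addition of H–B across C1=C10 from the α face (anti to the angular C5 methyl, the cyclopropane and the 9β-oxygen) with boron on the less substituted C1, and oxidation with retention, sets 1α-OH (1S) and 10α-H (10S, trans ring fusion), as in the hydroboration of steroidal 5-enes.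

Step 8
Reactants: 13 diol
Product: 14 1α-(tert-butyldimethylsilyloxy)-7αH,8αH,10αH-8,11-cycloeremophilan-9β-ol
Conditions: TBSCl (1.1 equiv), imidazole, CH2Cl2, −10 °C
Reagents that add atoms: tert-butyldimethylsilyl chloride, CC(C)(C)[Si](C)(C)Cl
Why: Site-selective silylation; the equatorial C1 hydroxyl reacts, whereas the C9 hydroxyl, flanked by the ring fusion and the gem-dimethylcyclopropane, does not.

Step 9
Reactants: 14 mono-silyl ether
Product: 15 1α-(tert-butyldimethylsilyloxy)-7αH,8αH,10αH-8,11-cycloeremophilan-9-one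
Conditions: Dess–Martin periodinane, pyridine, CH2Cl2, 0 °C → rt
Reagents that add atoms: none
Why: Dess–Martin oxidation under buffered, near-neutral conditions gives the cyclopropyl ketone without epimerising the new α-stereocentre C10.

Step 10
Reactants: 15 cyclopropyl ketone
Product: 16 1α-(tert-butyldimethylsilyloxy)-9-(trimethylsilyloxy)-10αH-eremophila-8,11-diene
Conditions: Cp2TiCl2 (10 mol %), Zn dust (20 mol %), Co(salen) (5 mol %), Me3SiCl (1.5 equiv), 2,4,6-collidine (2 equiv), THF, 25 °C
Reagents that add atoms: chlorotrimethylsilane, C[Si](C)(C)Cl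
Why: Proposed new method: radical redox-relay eliminative ring opening of a gem-dimethylcyclopropyl ketone, which forms the C11=C12 bond of the isopropenyl group and the C8=C9 enol silane bond. Trivalent titanium (Cp2TiCl from Cp2TiCl2/Zn) binds the C9 carbonyl and by inner-sphere electron transfer cleaves the exocyclic C8–C11 cyclopropane bond, the one aligned with the carbonyl π system, giving a tertiary C11 radical and a tetravalent-titanium enolate. Divalent Co(salen) then takes a hydrogen atom from one of the two methyl groups (six accessible H against one hindered ring C7–H), so the isopropenyl alkene forms and not the isopropylidene. Me3SiCl silylates the enolate, and collidine deprotonates the trivalent cobalt hydride to monovalent cobalt, which returns the electron to titanium; the process is redox-neutral. C7 keeps its configuration, and the enol silane forms only toward C8, which directs the next oxidation to C8 and not C10. Closest known reaction types: titanium/cobalt radical redox-relay isomerisation of epoxides to allylic alcohols, and trivalent-titanium-catalysed radical ring opening of cyclopropyl ketones in formal [3+2] cycloadditions.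

Step 11
Reactants: 16 enol silane
Product: 18 1α-(tert-butyldimethylsilyloxy)-8α-hydroxy-10αH-eremophil-11-en-9-one, via silyloxy epoxide 17 (not isolated)
Conditions: dimethyldioxirane (1.05 equiv, acetone), CH2Cl2, −78 °C; then 10% aq. citric acid, THF, 0 °C
Reagents that add atoms: dimethyldioxirane, CC1(C)OO1
Why: Rubottom oxidation; the electron-rich enol silane is epoxidised much faster than the isopropenyl alkene and from the α face, anti to the adjacent β-isopropenyl group and the β C5 methyl, and acid opens the silyloxy epoxide to the 8α-hydroxy ketone (8R).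

Step 12
Reactants: 18 α-hydroxy ketone; 19 angelic acid
Product: 21 8α-angeloyloxy-1α-(tert-butyldimethylsilyloxy)-10αH-eremophil-11-en-9-one, via mixed anhydride 20 (not isolated)
Conditions: 19, 2,4,6-trichlorobenzoyl chloride, Et3N, toluene, rt; then 18, 80 °C
Reagents that add atoms: none
Why: Yamaguchi-type mixed-anhydride esterification run without a nucleophilic amine catalyst, so the Z (angelate) geometry is kept; O-acylation leaves C8 unchanged.

Step 13
Reactants: 21 silyl ether
Product: 22 8α-angeloyloxy-1α-hydroxy-10αH-eremophil-11-en-9-one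
Conditions: HF·pyridine, pyridine, THF, 0 °C → rt
Reagents that add atoms: none
Why: Fluoride-mediated desilylation under mildly acidic conditions that leave the angelate, the isopropenyl group and the α-acyloxy ketone untouched.

Step 14
Reactants: 22 β-hydroxy ketone
Product: 23 1α-acetoxy-8α-angeloyloxy-10αH-eremophil-11-en-9-one (target)
Conditions: Ac2O, pyridine, DMAP (cat.), CH2Cl2, 0 °C
Reagents that add atoms: acetic anhydride, CC(=O)OC(C)=O
Why: Standard acetylation of the equatorial C1 alcohol with retention, under conditions too mild for retro-aldol cleavage or β-elimination.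

**Compound list**
1 | (+)-3-carene, (1S,6R)-3,7,7-trimethylbicyclo[4.1.0]hept-3-ene | CC3(C)[C@H]1CC(C)=CC[C@H]13 | starting material
2 | (−)-car-3-en-5-one, (1R,6S)-4,7,7-trimethylbicyclo[4.1.0]hept-3-en-2-one | CC3(C)[C@H]1CC(C)=CC(=O)[C@H]13 | intermediate
3 | 2,3-dibromopropene | C=C(Br)CBr | starting material
4 | (1,3-dioxolan-2-ylmethyl)magnesium bromide | Br[Mg]CC1OCCO1 | starting material
5 | 2-(3-bromobut-3-en-1-yl)-1,3-dioxolane | C=C(Br)CCC1OCCO1 | intermediate
6 | [4-(1,3-dioxolan-2-yl)but-1-en-2-yl]magnesium bromide | C=C([Mg]Br)CCC1OCCO1 | intermediate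
7 | trimethylsilyl enol ether of 8, {[(1R,4S,6S)-4-[4-(1,3-dioxolan-2-yl)but-1-en-2-yl]-4,7,7-trimethylbicyclo[4.1.0]hept-2-en-2-yl]oxy}trimethylsilane | CC3(C)[C@H]1C[C@](C)(C(=C)CCC4OCCO4)C=C(O[Si](C)(C)C)[C@H]13 | intermediate
8 | (1R,4S,6S)-4-[4-(1,3-dioxolan-2-yl)but-1-en-2-yl]-4,7,7-trimethylbicyclo[4.1.0]heptan-2-one (alkenyl group trans, C4 methyl cis to the cyclopropane) | CC3(C)[C@H]1C[C@](C)(C(=C)CCC4OCCO4)CC(=O)[C@H]13 | intermediate
9 | (1R,4S,6S)-4,7,7-trimethyl-4-(5-oxopent-1-en-2-yl)bicyclo[4.1.0]heptan-2-one | CC3(C)[C@H]1C[C@](C)(C(=C)CCC=O)CC(=O)[C@H]13 | intermediate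
10 | 7αH,8αH-8,11-cycloeremophila-1(10),4(15)-dien-9-one (5β-methyl, cyclopropane on the β face) | CC3(C)[C@H]1C[C@@]2(C)C(C(=O)[C@H]13)=CCCC2=C | intermediate
11 | 7αH,8αH-8,11-cycloeremophil-1(10)-en-9-one (4β,5β-dimethyl) | CC3(C)[C@H]1C[C@@]2(C)C(C(=O)[C@H]13)=CCC[C@@H]2C | intermediate
12 | 7αH,8αH-8,11-cycloeremophil-1(10)-en-9β-ol | CC3(C)[C@H]1C[C@@]2(C)C([C@@H](O)[C@H]13)=CCC[C@@H]2C | intermediate
13 | 7αH,8αH,10αH-8,11-cycloeremophilane-1α,9β-diol | CC3(C)[C@H]1C[C@@]2(C)[C@H]([C@@H](O)[C@H]13)[C@@H](O)CC[C@@H]2C | intermediate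
14 | 1α-(tert-butyldimethylsilyloxy)-7αH,8αH,10αH-8,11-cycloeremophilan-9β-ol | CC3(C)[C@H]1C[C@@]2(C)[C@H]([C@@H](O)[C@H]13)[C@@H](O[Si](C)(C)C(C)(C)C)CC[C@@H]2C | intermediate
15 | 1α-(tert-butyldimethylsilyloxy)-7αH,8αH,10αH-8,11-cycloeremophilan-9-one | CC3(C)[C@H]1C[C@@]2(C)[C@H](C(=O)[C@H]13)[C@@H](O[Si](C)(C)C(C)(C)C)CC[C@@H]2C | intermediate
16 | 1α-(tert-butyldimethylsilyloxy)-9-(trimethylsilyloxy)-10αH-eremophila-8,11-diene (7β-isopropenyl) | C=C(C)[C@H]1C[C@@]2(C)[C@H](C(O[Si](C)(C)C)=C1)[C@@H](O[Si](C)(C)C(C)(C)C)CC[C@@H]2C | intermediate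
17 | 8α,9α-epoxy-1α-(tert-butyldimethylsilyloxy)-9β-(trimethylsilyloxy)-10αH-eremophil-11-ene | C=C(C)[C@H]1C[C@@]2(C)[C@H]([C@]3(O[Si](C)(C)C)O[C@H]13)[C@@H](O[Si](C)(C)C(C)(C)C)CC[C@@H]2C | intermediate
18 | 1α-(tert-butyldimethylsilyloxy)-8α-hydroxy-10αH-eremophil-11-en-9-one | C=C(C)[C@H]1C[C@@]2(C)[C@H](C(=O)[C@@H]1O)[C@@H](O[Si](C)(C)C(C)(C)C)CC[C@@H]2C | intermediate
19 | angelic acid, (Z)-2-methylbut-2-enoic acid | C/C=C(/C)C(=O)O | starting material
20 | angelic 2,4,6-trichlorobenzoic anhydride | C/C=C(/C)C(=O)OC(=O)c1c(Cl)cc(Cl)cc1Cl | intermediate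
21 | 8α-angeloyloxy-1α-(tert-butyldimethylsilyloxy)-10αH-eremophil-11-en-9-one | C=C(C)[C@H]1C[C@@]2(C)[C@H](C(=O)[C@@H]1OC(=O)/C(C)=C\C)[C@@H](O[Si](C)(C)C(C)(C)C)CC[C@@H]2C | intermediate
22 | 8α-angeloyloxy-1α-hydroxy-10αH-eremophil-11-en-9-one | C=C(C)[C@H]1C[C@@]2(C)[C@H](C(=O)[C@@H]1OC(=O)/C(C)=C\C)[C@@H](O)CC[C@@H]2C | intermediate
23 | 1α-acetoxy-8α-angeloyloxy-10αH-eremophil-11-en-9-one, (1S,4S,5R,7R,8R,10S) | C=C(C)[C@H]1C[C@@]2(C)[C@H](C(=O)[C@@H]1OC(=O)/C(C)=C\C)[C@@H](OC(C)=O)CC[C@@H]2C | target

**Totals**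
Total step count: 14. Longest linear sequence: 13 steps (steps 1 and 3–14, from (+)-3-carene); step 2 is a one-step side branch.

**Three steps most likely to fail, with fallbacks**

Step 10 (the proposed new ring opening). The titanium may not reduce the hindered alkyl cyclopropyl ketone, or the cobalt may give some isopropylidene isomer. The fallback uses known chemistry, sets out from 15 and returns at 16. Ring opening of 15 with iodotrimethylsilane (CH2Cl2, −40 °C; the known homoconjugate opening of cyclopropyl ketones, with iodide attacking the tertiary C11) gives the tertiary iodide silyl enol ether F1. Dehydroiodination of F1 with DBU in toluene (0 °C → rt) gives 16. The ketone stays masked as the enol silane, so base cannot re-close the cyclopropane. Any isopropylidene isomer is removed after step 11.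

Step 12 (angeloylation). The hindered axial α-ketol may react slowly, and heating with Et3N risks angelate-to-tiglate isomerisation or epimerisation α to the ketone. The fallback builds the Z alkene on the substrate instead; it sets out from 18 and returns at 21. Compound 18 is esterified with 2-[bis(2,2,2-trifluoroethoxy)phosphoryl]propanoic acid (N,N′-dicyclohexylcarbodiimide, DMAP cat., CH2Cl2, 0 °C) to give the phosphonopropionate ester F2 (mixture of epimers at the phosphonate carbon). Z-selective Still–Gennari olefination of F2 (KN(SiMe3)2 1.0 equiv, 18-crown-6, THF, −78 °C, then acetaldehyde) gives 21. The phosphonate C–H is far more acidic than the ketone α-hydrogens, so one equivalent of base at −78 °C leaves the ketone alone.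

Step 5 (facial selectivity at C4). If the hydrogenation gives a poor 4β:4α ratio or isomerises the exocyclic alkene, C4 is set by hydroboration and deoxygenation instead. This fallback sets out from 10 and returns at 12, bypassing 11. Luche reduction of 10 (NaBH4, CeCl3·7H2O, MeOH) gives the dienol F3. The bulky 9-borabicyclo[3.3.1]nonane (2.2 equiv, THF; then NaOH/H2O2) adds only to the 1,1-disubstituted alkene, from the α face, to give the 15-hydroxy compound F4 with 4α-H. Selective tosylation of the primary alcohol (TsCl, pyridine, 0 °C) gives the tosylate F5. Reduction of F5 with LiEt3BH (THF, 0 °C → rt) gives 12.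

**Further compounds**
F1 | step 10 | 1α-(tert-butyldimethylsilyloxy)-11-iodo-9-(trimethylsilyloxy)-10αH-eremophil-8-ene | CC(C)(I)[C@H]1C[C@@]2(C)[C@H](C(O[Si](C)(C)C)=C1)[C@@H](O[Si](C)(C)C(C)(C)C)CC[C@@H]2C
F2 | step 12 | 1α-(tert-butyldimethylsilyloxy)-9-oxo-10αH-eremophil-11-en-8α-yl 2-[bis(2,2,2-trifluoroethoxy)phosphoryl]propanoate | C=C(C)[C@H]1C[C@@]2(C)[C@H](C(=O)[C@@H]1OC(=O)C(C)P(=O)(OCC(F)(F)F)OCC(F)(F)F)[C@@H](O[Si](C)(C)C(C)(C)C)CC[C@@H]2C
F3 | step 5 | 7αH,8αH-8,11-cycloeremophila-1(10),4(15)-dien-9β-ol | CC3(C)[C@H]1C[C@@]2(C)C([C@@H](O)[C@H]13)=CCCC2=C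
F4 | step 5 | 7αH,8αH-8,11-cycloeremophil-1(10)-ene-9β,15-diol (4α-H) | CC3(C)[C@H]1C[C@@]2(C)C([C@@H](O)[C@H]13)=CCC[C@@H]2CO
F5 | step 5 | 9β-hydroxy-7αH,8αH-8,11-cycloeremophil-1(10)-en-15-yl 4-methylbenzenesulfonate | CC3(C)[C@H]1C[C@@]2(C)C([C@@H](O)[C@H]13)=CCC[C@@H]2COS(=O)(=O)c4ccc(C)cc4
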